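**Assumptions (one line each)**
- The SMILES is read as trans,trans-(2S,3S,2'S,3'S): both dihydrobenzofurans are 2,3-trans and have the same spatial sense.
- All phenols are carried as methyl ethers until the last step.
- Simple reagents that deliver atoms (paraformaldehyde, Tf2O) are given with SMILES but not numbered.
- "Ring B" is the dihydrofuran fused to the central resorcinol ring. "Ring A" is the dihydrofuran fused to the styryl-bearing ring.
- The TADDOL enantiomer that gives the (S,S) sense is assumed to be (R,R); both antipodes would be screened.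

**Retrosynthetic overview**
1. Target 14 comes from heptamethyl ether 13 by BBr3 demethylation. 13 comes from a Heck reaction of 3,5-dimethoxystyrene on the ring-A aryl triflate 11.
2. Ring A forms by an enantioselective formal [3+2] of p-benzoquinone (9) with the stilbene alkene of (+)-ε-viniferin pentamethyl ether (8). This desymmetrises and dearomatises a symmetric feedstock and sets C2/C3 trans. The quinone's second C=O becomes the C5–OH that carries the styryl group.
3. 8 comes from a Horner–Wadsworth–Emmons (HWE) reaction on aldehyde 6. The aldehyde comes from OH-directed ortho-formylation of phenol 3, followed by removal of the directing OH.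
4. Ring B forms first, by the same type of [3+2] between 2-methoxy-1,4-benzoquinone (1) and trimethylresveratrol (2).
5. Ring order is B, then A. All four stereocentres come from two catalyst-controlled, trans-selective annulations.

---

**Step 1**
Reactants: 1 (2-methoxy-1,4-benzoquinone); 2 ((E)-3,4',5-trimethoxystilbene)
Product: 3 ((2S,3S)-trans-3-(3,5-dimethoxyphenyl)-6-methoxy-2-(4-methoxyphenyl)-2,3-dihydrobenzofuran-5-ol)
Conditions: (R,R)-TADDOL–Ti(IV) Lewis acid (20 mol %), 4 Å MS, CH2Cl2, −78 → −20 °C
Reagents that add atoms: none
Why: Proposed new method: the chiral Ti(IV) chelates C1=O and the 2-OMe of 1 and directs C5 attack by the stilbene carbon bearing the 3,5-dimethoxyphenyl group. The resulting p-anisyl benzylic cation is closed by the C4 oxygen (enolised ketone) to give the trans dihydrofuran. Tautomerisation then rearomatises the ring, leaving the 5-OH. The closest known reaction is the Engler Lewis-acid [3+2] of 2-alkoxybenzoquinones with styrenes, here with a stilbene and an enantioselective catalyst; the catalyst face selectivity sets C2/C3.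

**Step 2**
Reactants: 3
Product: 4 (the C4-formyl phenol, i.e. the salicylaldehyde)
Conditions: MgCl2, Et3N, (CH2O)n, MeCN, 80 °C
Reagents that add atoms: paraformaldehyde, C=O (supplies the CHO carbon and oxygen)
Why: Casnati–Skattebøl formylation is strictly ortho to the OH, and C4 is the only free ortho position of 3 (C6 carries OMe, C7a is para and blocked); the conditions are basic, so the benzylic C–O bonds and both stereocentres are untouched.

**Step 3**
Reactants: 4
Product: 5 (aryl triflate of 4)
Conditions: Tf2O, pyridine, CH2Cl2, 0 °C
Reagents that add atoms: Tf2O, O=S(=O)(OS(=O)(=O)C(F)(F)F)C(F)(F)F (the triflyl group stays in the product)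
Why: Standard phenol triflation. It converts the OH, which has served as the ortho director, into a leaving group for reduction; no stereocentre is involved.

**Step 4**
Reactants: 5
Product: 6 (aldehyde with H in place of OTf, CHO retained at C4)
Conditions: Pd(OAc)2 (5 mol %), dppf, HCO2H, Et3N, DMF, 70 °C
Reagents that add atoms: none (formate supplies only H)
Why: Cacchi-type Pd-catalysed hydrogenolysis of the aryl triflate removes the extra oxygen that the quinone route leaves at C5, giving the 6-oxygenated benzofuran of the target. The aldehyde, methyl ethers and the benzylic stereocentres survive.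

**Step 5**
Reactants: 6; 7 (diethyl (4-methoxybenzyl)phosphonate)
Product: 8 ((+)-ε-viniferin pentamethyl ether: trans-2,3-diaryl-4-[(E)-4-methoxystyryl] dihydrobenzofuran, (2S,3S))
Conditions: NaH, THF, 0 °C → rt
Reagents that add atoms: none (the phosphonate is numbered reactant 7)
Why: HWE olefination of the aldehyde is E-selective and builds the stilbene that is the substrate for ring A; the mild base leaves C2/C3 intact.

**Step 6**
Reactants: 8; 9 (p-benzoquinone)
Product: 10 (phenol with ring A and ring B formed; ring A is (2S,3S)-trans, 5-OH)
Conditions: (R,R)-TADDOL–Ti(IV) (30 mol %), 4 Å MS, 2 equiv 9, CH2Cl2/PhMe, −40 → 0 °C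
Reagents that add atoms: none (9 is a numbered reactant; its C6H4O2 becomes ring A)
Why: Proposed new method: the Lewis-acid-activated symmetric quinone is attacked at carbon by the nucleophilic terminus of 8, i.e. the alkene carbon attached to the resorcinol ring. The p-anisyl benzylic cation is then closed by the neighbouring quinone oxygen, and tautomerisation gives the 5-hydroxy-dihydrobenzofuran. The closest known reaction is the Engler quinone–styrene [3+2] (here without a chelating 2-alkoxy group); the catalyst selects the alkene face and the stepwise cation closure gives trans C2/C3.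

**Step 7**
Reactants: 10
Product: 11 (ring-A C5 aryl triflate)
Conditions: Tf2O, pyridine, CH2Cl2, 0 °C
Reagents that add atoms: Tf2O, O=S(=O)(OS(=O)(=O)C(F)(F)F)C(F)(F)F
Why: Activates the quinone-derived phenol for C–C coupling; no stereocentre is affected.

**Step 8**
Reactants: 11; 12 (3,5-dimethoxystyrene)
Product: 13 (heptamethyl ether of the target, E-stilbene)
Conditions: Pd(OAc)2 (10 mol %), dppp, Et3N, DMF, 90 °C
Reagents that add atoms: none (12 is a numbered reactant)
Why: Mizoroki–Heck coupling of an aryl triflate with a styrene gives the E-stilbene. 11 contains no other alkene, because the only alkene of 8 was consumed in step 6, so the coupling is chemoselective.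

**Step 9**
Reactants: 13
Product: 14 (trans-diptoindonesin B)
Conditions: BBr3 (15 equiv), CH2Cl2, −78 → 0 °C, then MeOH/aq. NaHCO3
Reagents that add atoms: none (Br is not retained)
Why: BBr3 cleaves all seven aryl methyl ethers (the known conditions for ε-viniferin permethyl ether). Keeping the temperature at or below 0 °C avoids ionisation of the benzylic C2–O bonds, so C2 is not epimerised and the stereocentres set in steps 1 and 6 are retained.

---

**Compound list**

| No. | Name | SMILES | Role |
|---|---|---|---|
| 1 | 2-methoxy-1,4-benzoquinone | COC1=CC(=O)C=CC1=O | starting material |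
| 2 | (E)-3,4',5-trimethoxystilbene | COc1ccc(/C=C/c2cc(OC)cc(OC)c2)cc1 | starting material |
| 3 | (2S,3S)-trans-dihydrobenzofuran-5-ol from step 1 | COc1ccc(cc1)[C@H]2Oc3cc(OC)c(O)cc3[C@@H]2c2cc(OC)cc(OC)c2 | intermediate |
| 4 | C4-formyl phenol (salicylaldehyde) | COc1ccc(cc1)[C@H]2Oc3cc(OC)c(O)c(C=O)c3[C@@H]2c2cc(OC)cc(OC)c2 | intermediate |
| 5 | aryl triflate of 4 | COc1ccc(cc1)[C@H]2Oc3cc(OC)c(OS(=O)(=O)C(F)(F)F)c(C=O)c3[C@@H]2c2cc(OC)cc(OC)c2 | intermediate |
| 6 | C4-formyl dihydrobenzofuran (no C5 oxygen) | COc1ccc(cc1)[C@H]2Oc3cc(OC)cc(C=O)c3[C@@H]2c2cc(OC)cc(OC)c2 | intermediate |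
| 7 | diethyl (4-methoxybenzyl)phosphonate | CCOP(=O)(OCC)Cc1ccc(OC)cc1 | starting material |
| 8 | (+)-ε-viniferin pentamethyl ether | COc1ccc(cc1)[C@H]2Oc3cc(OC)cc(/C=C/c4ccc(OC)cc4)c3[C@@H]2c2cc(OC)cc(OC)c2 | intermediate |
| 9 | p-benzoquinone | O=C1C=CC(=O)C=C1 | starting material |
| 10 | bis-dihydrobenzofuran with ring-A 5-OH, pentamethyl ether | COc1ccc([C@H]2Oc3ccc(O)cc3[C@@H]2c2cc(OC)cc3c2[C@H](c2cc(OC)cc(OC)c2)[C@@H](c2ccc(OC)cc2)O3)cc1 | intermediate |
| 11 | aryl triflate of 10 | COc1ccc([C@H]2Oc3ccc(OS(=O)(=O)C(F)(F)F)cc3[C@@H]2c2cc(OC)cc3c2[C@H](c2cc(OC)cc(OC)c2)[C@@H](c2ccc(OC)cc2)O3)cc1 | intermediate |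
| 12 | 3,5-dimethoxystyrene | C=Cc1cc(OC)cc(OC)c1 | starting material |
| 13 | heptamethyl ether of the target | COc1ccc([C@H]2Oc3ccc(/C=C/c4cc(OC)cc(OC)c4)cc3[C@@H]2c2cc(OC)cc3c2[C@H](c2cc(OC)cc(OC)c2)[C@@H](c2ccc(OC)cc2)O3)cc1 | intermediate |
| 14 | trans-diptoindonesin B | Oc1ccc([C@H]2Oc3ccc(/C=C/c4cc(O)cc(O)c4)cc3[C@@H]2c2cc(O)cc3c2[C@H](c2cc(O)cc(O)c2)[C@@H](c2ccc(O)cc2)O3)cc1 | target |

---

**Step count:** total 9 steps; longest linear sequence 9 steps (1 → 3 → 4 → 5 → 6 → 8 → 10 → 11 → 13 → 14, counting the numbered steps 1–9).

**Three steps most likely to fail**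
1. **Step 6 (ring-A [3+2]):** the alkene is hindered, unsubstituted quinone has no chelating handle (so ee may be low), and the electron-rich resorcinol ring of 8 may add to the quinone instead. Fallback: build ring A stepwise from aldehyde 6. Add an ArLi derived from a 2-(MOM-oxy)-5-(3,5-dimethoxystyryl)bromobenzene to 6, deprotect to the o-hydroxybenzhydrol, and run an o-quinone-methide [4+1] annulation with a 4-methoxybenzyl sulfonium ylide under chiral-sulfide control.
2. **Step 1 (asymmetric Engler-type [3+2] with a stilbene):** enantioselectivity and yield are uncertain because of competing quinone redox chemistry. Fallback: run the reaction racemic with an achiral Lewis acid (TiCl4) and resolve 3 (or 8) by preparative chiral HPLC. Alternatively, semi-synthesise 8 by permethylation of natural (+)-ε-viniferin.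
3. **Step 9 (BBr3 global demethylation):** the benzylic aryl ethers may ring-open and the stilbene may degrade. Fallback: carry the phenols as benzyl ethers from the start (benzylated 2, 7 and 12) and remove them in the last step with BCl3/pentamethylbenzene at −78 °C, which avoids alkene hydrogenation.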